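**Assumptions.** The absolute configuration is taken exactly as drawn in the SMILES: (2R,4R), i.e. the 2-phenyl and 4-aryl groups of the flavan are trans. Compound 1 is taken as a catalogue compound (otherwise one bromination step from 4-methoxyphenol).

## Retrosynthetic overview

1. Cut the flavan C4–chalcone C3' bond last: anodic dehydrogenative coupling of a (2R)-7-hydroxyflavan with 2',6'-dihydroxy-4'-methoxychalcone, with C4 set trans to the C2 phenyl.
2. Chalcone: Claisen–Schmidt condensation of the acetophenone with benzaldehyde.
3. Flavan pyran ring: C4–C4a bond by phenoxide cycloalkylation of an aryl 3-chloro-1-phenylpropyl ether; C2–O bond by Mitsunobu inversion of (S)-3-chloro-1-phenylpropan-1-ol, the only purchased stereocentre.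
4. A-ring: C2-symmetric 2,5-dimethoxyresorcinol from 2,6-dibromo-4-methoxyphenol (methylation, double hydroxylation); the symmetry removes every regiochemical question.
5. Ring order: all benzene rings are bought; the pyran ring is closed in step 4; no ring is formed afterwards.

## Route

**Step 1**
Reactants: 1, 2,6-dibromo-4-methoxyphenol
Product: 2, 1,3-dibromo-2,5-dimethoxybenzene
Conditions: MeI, K2CO3, acetone, reflux
Reagents that add atoms: iodomethane, CI
Why: Williamson O-methylation of an acidic, hindered phenol; the aryl bromides are inert.

**Step 2**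
Reactants: 2, 1,3-dibromo-2,5-dimethoxybenzene
Product: 3, 2,5-dimethoxybenzene-1,3-diol
Conditions: Pd2(dba)3 (2 mol%), t-BuXPhos (8 mol%), KOH, dioxane/H2O (1:1), 100 °C, degassed; then degassed aq. HCl
Reagents that add atoms: potassium hydroxide, [K+].[OH-]
Why: Twofold Pd-catalysed hydroxylation of aryl bromides (C–O cross-coupling with hydroxide); the methyl ethers survive, and the product is kept air-free because it is electron-rich.

**Step 3**
Reactants: 3, 2,5-dimethoxybenzene-1,3-diol (2.5 equiv, excess recovered); 4, (S)-3-chloro-1-phenylpropan-1-ol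
Product: 5, 3-[(1R)-3-chloro-1-phenylpropoxy]-2,5-dimethoxyphenol
Conditions: PPh3, DIAD, THF, 0 °C to rt
Reagents that add atoms: none
Why: Mitsunobu etherification proceeds by SN2 inversion at the benzylic carbinol, so the (S)-alcohol gives the (R)-ether; the two OH groups of 3 are equivalent, excess diol suppresses the bis-ether, and the primary chloride is untouched.

**Step 4**
Reactants: 5, 3-[(1R)-3-chloro-1-phenylpropoxy]-2,5-dimethoxyphenol
Product: 6, (2R)-5,8-dimethoxy-2-phenylchroman-7-ol [(2R)-7-hydroxy-5,8-dimethoxyflavan]
Conditions: KOt-Bu (1.05 equiv), NaI (0.3 equiv), t-BuOH, 0.01 M, 80 °C, Ar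
Reagents that add atoms: none
Why: Ar2-6 phenoxide cycloalkylation (intramolecular para-C-alkylation of a phenoxide): the only H-bearing carbon ortho to the tether is para to O⁻ and attacks the primary halide (iodide formed in situ) to close the six-membered ring, then rearomatises; the stereocentre is not involved and stays R.

**Step 5**
Reactants: 7, 1-(2,6-dihydroxy-4-methoxyphenyl)ethan-1-one; 8, benzaldehyde
Product: 9, (E)-1-(2,6-dihydroxy-4-methoxyphenyl)-3-phenylprop-2-en-1-one (2',6'-dihydroxy-4'-methoxychalcone)
Conditions: 50% aq. KOH, EtOH, 0 °C to rt, 48 h; then cold 1 M HCl to pH 5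
Reagents that add atoms: none
Why: Claisen–Schmidt aldol condensation gives the thermodynamic E-enone; cold, mildly acidic work-up avoids oxa-Michael closure to the flavanone.

**Step 6**
Reactants: 6, (2R)-5,8-dimethoxy-2-phenylchroman-7-ol; 9, 2',6'-dihydroxy-4'-methoxychalcone (2.5 equiv, excess recovered)
Product: 10, (E)-1-{2,6-dihydroxy-3-[(2R,4R)-7-hydroxy-5,8-dimethoxy-2-phenylchroman-4-yl]-4-methoxyphenyl}-3-phenylprop-2-en-1-one
Conditions: undivided cell, graphite anode / Pt cathode, constant current 2 mA cm⁻², 1.8 F mol⁻¹ (on 6), n-Bu4NPF6 (0.1 M), HFIP/CH2Cl2 (1:1), 0 °C, Ar, dark; chromatography removes the minor 2,4-cis isomer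
Reagents that add atoms: none
Why: Proposed new method: anodic dehydrogenative C(sp3)–H/C(sp2)–H cross-coupling of an unprotected flavan with an acylphloroglucinol. The tetra-oxygenated phenol 6 should be the most easily oxidised species in the mixture (the ring of 9 is acyl-deactivated), and its 2e⁻/2H⁺ oxidation gives the C4 para-quinone methide, a benzylic cation stabilised by O1, 5-OMe and the 7-oxygen in HFIP. Friedel–Crafts capture by C3' of 9 (C3' and C5' are equivalent, so one regioisomer) occurs quasi-axially and anti to the equatorial 2-phenyl, with the 5-OMe peri interaction keeping the new aryl axial, which gives 2,4-trans = 4R. H2 evolves at Pt, so no chemical oxidant is needed, and the product resists re-oxidation because its C4–H lies in the arene plane. Closest known reaction types: DDQ-mediated oxidative C4 functionalisation of flavans, acid-catalysed flavan-4-ol/phloroglucinol condensation (both 2,4-trans-selective), and anodic generation of p-quinone methides from 4-alkylphenols.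

## Compound list

1 | 2,6-dibromo-4-methoxyphenol | COc1cc(Br)c(O)c(Br)c1 | starting material
2 | 1,3-dibromo-2,5-dimethoxybenzene | COc1cc(Br)c(OC)c(Br)c1 | intermediate
3 | 2,5-dimethoxybenzene-1,3-diol | COc1cc(O)c(OC)c(O)c1 | intermediate
4 | (S)-3-chloro-1-phenylpropan-1-ol | O[C@@H](CCCl)c1ccccc1 | starting material
5 | 3-[(1R)-3-chloro-1-phenylpropoxy]-2,5-dimethoxyphenol | COc1cc(O)c(OC)c(O[C@H](CCCl)c2ccccc2)c1 | intermediate
6 | (2R)-5,8-dimethoxy-2-phenylchroman-7-ol | COc1cc(O)c(OC)c2c1CC[C@H](c1ccccc1)O2 | intermediate
7 | 1-(2,6-dihydroxy-4-methoxyphenyl)ethan-1-one | CC(=O)c1c(O)cc(OC)cc1O | starting material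
8 | benzaldehyde | O=Cc1ccccc1 | starting material
9 | (E)-1-(2,6-dihydroxy-4-methoxyphenyl)-3-phenylprop-2-en-1-one | COc1cc(O)c(C(=O)/C=C/c2ccccc2)c(O)c1 | intermediate
10 | (E)-1-{2,6-dihydroxy-3-[(2R,4R)-7-hydroxy-5,8-dimethoxy-2-phenylchroman-4-yl]-4-methoxyphenyl}-3-phenylprop-2-en-1-one | COc1cc(O)c(C(=O)/C=C/c2ccccc2)c(O)c1[C@H]1C[C@H](c2ccccc2)Oc2c(OC)c(O)cc(OC)c21 | target

## Summary

Total steps: 6. Longest linear sequence: 5 (steps 1, 2, 3, 4, 6).

Steps most likely to fail:

1. **Step 6 (proposed new electrochemical coupling).** Risks are over-oxidation of 6 to the flavylium ion or a quinone, phenol–arene biaryl coupling at C6, cathodic reduction of the enone, and a modest trans/cis ratio. Fallback (known chemistry): oxidise 6 with stoichiometric DDQ in CH2Cl2/MeOH to the 4-methoxyflavan, then run an acid-promoted (TMSOTf or TsOH) Friedel–Crafts coupling with 9, the established trans-selective flavan-4-ol(ether)/phloroglucinol condensation.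
2. **Step 4 (phenoxide Ar2-6 cycloalkylation).** Risks are intermolecular O-alkylation, slow chloride displacement and ipso attack at the OMe-bearing carbon. Fallback: close the ring with an aryl anion instead. Brominate 5 para to the OH (NBS), protect as the TBS ether, exchange Cl for I (NaI), carry out t-BuLi Br/Li exchange with Parham cycloalkylation at −78 °C, then remove TBS with TBAF.
3. **Step 3 (mono-Mitsunobu on the symmetric diol).** Risks are bis-etherification and partial SN1 erosion of ee at the benzylic carbon. Fallback: make the C–C bond first and the C–O bond last. Convert 3 to its bis-MOM ether, ortho-lithiate (n-BuLi) and alkylate with the TBS-protected iodide derived from 4, deprotect with HCl/MeOH, and close the pyran ring by intramolecular Mitsunobu (inversion to 2R), which has no statistical problem.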